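**Plan**
Oxolane numbering: O1, C2 (aryl), C3 (CH2OH), C4 (OH and arylmethyl), C5. Without C2, the atoms O1, C3, C4 and C5 form an oxetane that already carries the adjacent centres C3 and C4. This hidden four-membered ring lets C2 be added last, as a carbene carbon bearing its aryl group.
Cuts: C2–H back to C2–CO2R; then O1–C2 and C2–C3 together (oxetane plus aryl diazoester); then the aryl–CH2 bond of the C4 arylmethyl group (spiro-epoxide plus aryl Grignard reagent); then epoxide to methylene to oxetan-3-one; finally O1–C5 (propargylic alcohol).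
Forward: the oxetane is closed first by gold-carbene O–H insertion. A spiro-epoxide is built on it and opened by the first aryl unit. The oxolane then arises from the oxetane by ring enlargement with the second aryl unit, and decarboxylation and deprotection finish the route.
Stereochemistry: C3 comes from (R)-glyceraldehyde acetonide and migrates with retention. C4 comes from epoxidation of the 3-methyleneoxetane on the face away from the C3 side chain. C2 is set last by radical equilibration to the more stable 2,3-trans oxolane.

Key step: step 12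

Assumption: the ring enlargement may deliver either C2 epimer of the ester; the one with the aryl group trans to the C3 side chain is drawn, and both converge later because C2 becomes a planar radical in the decarboxylation.
Abbreviations: Ar = 4-benzyloxy-3-methoxyphenyl, TBDPS = tert-butyldiphenylsilyl, TES = triethylsilyl. Oxolanes are numbered as in the plan.

**Step 1**
Reactants: 1 (R)-2,2-dimethyl-1,3-dioxolane-4-carbaldehyde
Product: 2 (S)-4-ethynyl-2,2-dimethyl-1,3-dioxolane
Conditions: dimethyl (1-diazo-2-oxopropyl)phosphonate, K2CO3, MeOH, 0 °C → rt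
Reagents that add atoms: dimethyl (1-diazo-2-oxopropyl)phosphonate, CC(=O)C(=[N+]=[N-])P(=O)(OC)OC
Why: The Ohira–Bestmann variant of the Seyferth–Gilbert homologation converts the aldehyde into the terminal alkyne under K2CO3/MeOH, conditions known to leave this alpha-alkoxy stereocentre from the chiral pool intact (the descriptor changes from R to S only through the CIP ranking).

**Step 2**
Reactants: 2 (S)-4-ethynyl-2,2-dimethyl-1,3-dioxolane
Product: 3 (S)-but-3-yne-1,2-diol
Conditions: Dowex 50WX8 (H+ form), MeOH/H2O 9:1, rt
Reagents that add atoms: none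
Why: Acid-catalysed acetal hydrolysis on a sulfonic acid resin frees the 1,2-diol without affecting the alkyne or the stereocentre, and the water-soluble product is obtained by filtration and evaporation alone.

**Step 3**
Reactants: 3 (S)-but-3-yne-1,2-diol
Product: 4 (S)-1-(tert-butyldiphenylsilyloxy)but-3-yn-2-ol
Conditions: TBDPSCl (1.05 equiv), imidazole, CH2Cl2, 0 °C
Reagents that add atoms: tert-butyl(chloro)diphenylsilane, CC(C)(C)[Si](Cl)(c1ccccc1)c1ccccc1
Why: Sterically controlled silylation, in which the bulky chlorosilane takes the primary hydroxyl far faster than the secondary propargylic one; this large and weakly basic ether is chosen because it cannot compete as an oxygen nucleophile for the gold and rhodium carbenes of steps 4 and 12, shields one ring face in step 6 and leaves with fluoride in step 15.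

**Step 4**
Reactants: 4 (S)-1-(tert-butyldiphenylsilyloxy)but-3-yn-2-ol
Product: 5 (R)-2-[(tert-butyldiphenylsilyloxy)methyl]oxetan-3-one
Conditions: [(2-biphenylyl)Cy2P]AuNTf2 (5 mol %), methyl 5-bromopyridine-3-carboxylate N-oxide (2 equiv), HNTf2 (1.2 equiv), DCE, rt
Reagents that add atoms: methyl 5-bromopyridine-3-carboxylate N-oxide, COC(=O)c1cc(Br)c[n+]([O-])c1
Why: Gold-catalysed alkyne oxidation, a known one-step route from secondary propargylic alcohols to oxetan-3-ones: the N-oxide adds to the internal carbon of the gold-bound terminal alkyne, loss of the pyridine leaves an alpha-oxo gold carbene at the terminal carbon, and intramolecular O–H insertion closes the four-membered ring without touching the carbinol centre, which cannot racemise later because enolisation inside the oxetane is strongly disfavoured.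

**Step 5**
Reactants: 5 (R)-2-[(tert-butyldiphenylsilyloxy)methyl]oxetan-3-one
Product: 6 (S)-2-[(tert-butyldiphenylsilyloxy)methyl]-3-methylideneoxetane
Conditions: Cp2TiMe2 (2.5 equiv), toluene, 75 °C, dark
Reagents that add atoms: dimethyltitanocene Cp2TiMe2, C[Ti+2]C.c1cc[cH-]c1.c1cc[cH-]c1
Why: Petasis methylenation, in which the non-basic Cp2Ti=CH2 formed on heating olefinates the strained ketone through an oxatitanacyclobutane, so that the epimerisation at the alpha carbon or beta-elimination of the silyloxy group that a basic phosphorus ylide could cause is avoided.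

**Step 6**
Reactants: 6 (S)-2-[(tert-butyldiphenylsilyloxy)methyl]-3-methylideneoxetane
Product: 7 (3S,4R)-4-[(tert-butyldiphenylsilyloxy)methyl]-1,5-dioxaspiro[2.3]hexane (epoxide oxygen trans to the side chain)
Conditions: dimethyldioxirane (acetone solution), CH2Cl2, 0 °C
Reagents that add atoms: dimethyldioxirane, CC1(C)OO1
Why: Concerted dioxirane epoxidation under neutral conditions should occur on the face of the almost flat ring that is remote from the CH2OTBDPS group, which places the new C–O bond trans and the epoxide CH2 cis to the side chain and so sets the quaternary centre in the sense that direct addition of a benzyl nucleophile to ketone 5 could not give.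

**Step 7**
Reactants: 8 4-bromo-2-methoxyphenol
Product: 9 1-(benzyloxy)-4-bromo-2-methoxybenzene
Conditions: BnBr, K2CO3, acetone, reflux
Reagents that add atoms: benzyl bromide, BrCc1ccccc1
Why: Williamson ether synthesis of a phenoxide with a reactive benzylic halide, giving a phenol protecting group that survives magnesium, carbenes, zinc and fluoride and is removed in the last step.

**Step 8**
Reactants: 7 (3S,4R)-4-[(tert-butyldiphenylsilyloxy)methyl]-1,5-dioxaspiro[2.3]hexane; 9 1-(benzyloxy)-4-bromo-2-methoxybenzene
Product: 11 (2R,3S)-3-(Ar-methyl)-2-[(tert-butyldiphenylsilyloxy)methyl]oxetan-3-ol, via arylmagnesium bromide 10 (not isolated)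
Conditions: 9, Mg, THF, reflux; then CuI (10 mol %), 7, THF, −40 → −10 °C; aq NH4Cl
Reagents that add atoms: none
Why: Copper-catalysed SN2 opening of a 2,2-disubstituted epoxide by an aryl Grignard reagent takes place at the unhindered CH2 terminus, so the C–O bond at the quaternary centre and its configuration are kept, while the less reactive oxetane and the silyl ether are inert at this temperature.

**Step 9**
Reactants: 11 (2R,3S)-3-(Ar-methyl)-2-[(tert-butyldiphenylsilyloxy)methyl]oxetan-3-ol
Product: 12 (2R,3S)-3-(Ar-methyl)-2-[(tert-butyldiphenylsilyloxy)methyl]-3-(triethylsilyloxy)oxetane (silyloxy trans to the side chain)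
Conditions: TESOTf, 2,6-lutidine, CH2Cl2, −78 → 0 °C
Reagents that add atoms: triethylsilyl trifluoromethanesulfonate, CC[Si](CC)(CC)OS(=O)(=O)C(F)(F)F
Why: Silylation of a hindered tertiary alcohol with a silyl triflate and a non-nucleophilic base is standard, and it removes the only O–H bond that would otherwise be inserted by the carbene in step 12.

**Step 10**
Reactants: 13 2-(4-benzyloxy-3-methoxyphenyl)acetic acid
Product: 14 2,2,2-trichloroethyl 2-(4-benzyloxy-3-methoxyphenyl)acetate
Conditions: Cl3CCH2OH, DCC, DMAP (cat.), CH2Cl2, 0 °C → rt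
Reagents that add atoms: 2,2,2-trichloroethanol, OCC(Cl)(Cl)Cl
Why: Steglich esterification under neutral conditions; the trichloroethyl ester is chosen because it raises the electrophilicity of the derived carbene and can later be removed reductively at a site remote from the crowded C2.

**Step 11**
Reactants: 14 2,2,2-trichloroethyl 2-(4-benzyloxy-3-methoxyphenyl)acetate
Product: 15 2,2,2-trichloroethyl 2-(4-benzyloxy-3-methoxyphenyl)-2-diazoacetate
Conditions: 4-acetamidobenzenesulfonyl azide, DBU, MeCN, 0 °C → rt
Reagents that add atoms: 4-acetamidobenzenesulfonyl azide, CC(=O)Nc1ccc(cc1)S(=O)(=O)N=[N+]=[N-]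
Why: Regitz diazo transfer to the DBU-generated ester enolate of an arylacetate is the standard entry to aryldiazoacetates, trichloroethyl esters included.

**Step 12**
Reactants: 12 (2R,3S)-3-(Ar-methyl)-2-[(tert-butyldiphenylsilyloxy)methyl]-3-(triethylsilyloxy)oxetane; 15 2,2,2-trichloroethyl 2-(4-benzyloxy-3-methoxyphenyl)-2-diazoacetate
Product: 17 2,2,2-trichloroethyl (2R,3S,4R)-2-Ar-4-(Ar-methyl)-3-[(tert-butyldiphenylsilyloxy)methyl]-4-(triethylsilyloxy)oxolane-2-carboxylate, via oxonium ylide 16 (not isolated)
Conditions: Rh2(OAc)4 (2 mol %), 4 Å MS, CH2Cl2, reflux, 15 (2 equiv) added by syringe pump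
Reagents that add atoms: none
Why: Rh2(OAc)4 turns 15 into an electrophilic donor/acceptor rhodium carbene with loss of N2, and the exposed, strongly Lewis-basic oxygen of the strained ring of 12 adds to it, on the side away from the C3 side chain, to give oxonium ylide 16. In 16 the O1–C3 bond breaks homolytically and the resulting radical pair, still held together through O1–C5–C4, recombines at the former carbene carbon (1,2-Stevens shift), so that O1–C2 and C2–C3 are the two new bonds; the closest known reaction type is the ring enlargement of oxetanes to oxolanes by diazo esters under copper, rhodium or visible-light conditions. The oxolane is therefore closed by a four-to-five ring expansion driven by release of oxetane strain, the closing event being C2–C3 recombination, and not by cyclisation of an open chain. C3 should migrate with retention because the tethered radical pair collapses faster than the C3 radical can turn its other face to C2, C4 is not touched, and the new quaternary centre C2 is controlled only by the preference of the aryl group to lie trans to the C3 side chain, which need not be high since C2 is flattened again in step 14. Chemoselectivity for the oxetane oxygen is secured by the absence of O–H bonds and of any other dialkyl ether in 12 (silyl and aryl ethers are poor donors, and the trisubstituted arenes are too hindered for cyclopropanation by this bulky carbene). Regioselectivity for migration of C3 over C5 is secured by the better stabilised secondary radical and by the longer, more crowded O1–C3 bond of the ylide.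

**Step 13**
Reactants: 17 2,2,2-trichloroethyl (2R,3S,4R)-2-Ar-4-(Ar-methyl)-3-[(tert-butyldiphenylsilyloxy)methyl]-4-(triethylsilyloxy)oxolane-2-carboxylate
Product: 18 (2R,3S,4R)-2-Ar-4-(Ar-methyl)-3-[(tert-butyldiphenylsilyloxy)methyl]-4-(triethylsilyloxy)oxolane-2-carboxylic acid
Conditions: Zn dust, AcOH/THF 1:5, rt
Reagents that add atoms: none
Why: Reductive fragmentation of the trichloroethyl ester (zinc insertion into a C–Cl bond followed by beta-elimination of the carboxylate) acts at a carbon remote from the quaternary C2, so the crowding that would slow a saponification is irrelevant and silyl ethers, benzyl ethers and the alpha-alkoxy C–O bond are left alone.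

**Step 14**
Reactants: 18 (2R,3S,4R)-2-Ar-4-(Ar-methyl)-3-[(tert-butyldiphenylsilyloxy)methyl]-4-(triethylsilyloxy)oxolane-2-carboxylic acid
Product: 20 (2R,3S,4R)-2-Ar-4-(Ar-methyl)-3-[(tert-butyldiphenylsilyloxy)methyl]-4-(triethylsilyloxy)oxolane (2,3-trans), via 2,3-cis epimer 19 (not isolated)
Conditions: 9-mesityl-10-methylacridinium tetrafluoroborate (5 mol %), (4-ClC6H4S)2 (20 mol %), 2,6-lutidine (1 equiv), DCE, argon, 450 nm LEDs, rt; irradiation continued until the epimer composition at C2 is constant
Reagents that add atoms: none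
Why: Photoredox hydrodecarboxylation, known for alpha-oxy and arylacetic acids: the excited acridinium oxidises the carboxylate, loss of CO2 gives the planar benzylic alpha-oxy C2 radical, and hydrogen-atom transfer from the arenethiol formed from the disulfide should first deliver hydrogen anti to the C3 side chain (19), after which reversible abstraction of the weak, hydridic C2–H bond by the arenethiyl radical (thiol-catalysed radical epimerisation alpha to an ether oxygen) funnels the material to the more stable 2,3-trans isomer 20 under neutral conditions, avoiding the benzylic cation that an acid equilibration would generate and that the C4 arylmethyl ring would trap irreversibly as an aryltetralin.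

**Step 15**
Reactants: 20 (2R,3S,4R)-2-Ar-4-(Ar-methyl)-3-[(tert-butyldiphenylsilyloxy)methyl]-4-(triethylsilyloxy)oxolane
Product: 21 (3R,4S,5R)-5-Ar-3-(Ar-methyl)-4-(hydroxymethyl)oxolan-3-ol
Conditions: TBAF (4 equiv), THF, 0 °C → rt
Reagents that add atoms: none
Why: Fluoride-induced desilylation driven by Si–F bond formation removes the primary TBDPS and the tertiary TES ether in one operation and leaves benzyl ethers and all three stereocentres untouched.

**Step 16**
Reactants: 21 (3R,4S,5R)-5-Ar-3-(Ar-methyl)-4-(hydroxymethyl)oxolan-3-ol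
Product: 22 (3R,4S,5R)-5-(4-hydroxy-3-methoxyphenyl)-3-[(4-hydroxy-3-methoxyphenyl)methyl]-4-(hydroxymethyl)oxolan-3-ol
Conditions: H2 (1 atm), 10% Pd/C, EtOAc/EtOH, rt, stopped when 21 is consumed
Reagents that add atoms: none
Why: Catalytic hydrogenolysis cleaves the two phenolic benzyl ethers quickly under neutral conditions, well before the cyclic benzylic C2–O1 bond reacts, a selectivity that is routine for 2-aryloxolane lignans and is helped here by the absence of any slow-reacting alkyl benzyl ether.

**Compound list**
1 | (R)-2,2-dimethyl-1,3-dioxolane-4-carbaldehyde | CC1(C)OC[C@H](C=O)O1 | starting material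
2 | (S)-4-ethynyl-2,2-dimethyl-1,3-dioxolane | C#C[C@H]1COC(C)(C)O1 | intermediate
3 | (S)-but-3-yne-1,2-diol | C#C[C@H](O)CO | intermediate
4 | (S)-1-(tert-butyldiphenylsilyloxy)but-3-yn-2-ol | C#C[C@H](O)CO[Si](c1ccccc1)(c1ccccc1)C(C)(C)C | intermediate
5 | (R)-2-[(tert-butyldiphenylsilyloxy)methyl]oxetan-3-one | O=C1CO[C@@H]1CO[Si](c2ccccc2)(c2ccccc2)C(C)(C)C | intermediate
6 | (S)-2-[(tert-butyldiphenylsilyloxy)methyl]-3-methylideneoxetane | C=C1CO[C@@H]1CO[Si](c2ccccc2)(c2ccccc2)C(C)(C)C | intermediate
7 | (3S,4R)-4-[(tert-butyldiphenylsilyloxy)methyl]-1,5-dioxaspiro[2.3]hexane | C1O[C@]12CO[C@@H]2CO[Si](c3ccccc3)(c3ccccc3)C(C)(C)C | intermediate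
8 | 4-bromo-2-methoxyphenol | COc1cc(Br)ccc1O | starting material
9 | 1-(benzyloxy)-4-bromo-2-methoxybenzene | COc1cc(Br)ccc1OCc1ccccc1 | intermediate
10 | (4-benzyloxy-3-methoxyphenyl)magnesium bromide | COc1cc([Mg]Br)ccc1OCc1ccccc1 | intermediate
11 | (2R,3S)-3-[(4-benzyloxy-3-methoxyphenyl)methyl]-2-[(tert-butyldiphenylsilyloxy)methyl]oxetan-3-ol | COc1cc(C[C@]2(O)CO[C@@H]2CO[Si](c3ccccc3)(c3ccccc3)C(C)(C)C)ccc1OCc1ccccc1 | intermediate
12 | (2R,3S)-3-[(4-benzyloxy-3-methoxyphenyl)methyl]-2-[(tert-butyldiphenylsilyloxy)methyl]-3-(triethylsilyloxy)oxetane | COc1cc(C[C@]2(O[Si](CC)(CC)CC)CO[C@@H]2CO[Si](c3ccccc3)(c3ccccc3)C(C)(C)C)ccc1OCc1ccccc1 | intermediate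
13 | 2-(4-benzyloxy-3-methoxyphenyl)acetic acid | COc1cc(CC(=O)O)ccc1OCc1ccccc1 | starting material
14 | 2,2,2-trichloroethyl 2-(4-benzyloxy-3-methoxyphenyl)acetate | COc1cc(CC(=O)OCC(Cl)(Cl)Cl)ccc1OCc1ccccc1 | intermediate
15 | 2,2,2-trichloroethyl 2-(4-benzyloxy-3-methoxyphenyl)-2-diazoacetate | COc1cc(C(=[N+]=[N-])C(=O)OCC(Cl)(Cl)Cl)ccc1OCc1ccccc1 | intermediate
16 | oxonium ylide: oxetane 12 bearing on its ring oxygen the carbanionic C(Ar)(CO2CH2CCl3) unit | COc1cc(C[C@]2(O[Si](CC)(CC)CC)C[O+]([C-](C(=O)OCC(Cl)(Cl)Cl)c3ccc(OCc4ccccc4)c(OC)c3)[C@@H]2CO[Si](c3ccccc3)(c3ccccc3)C(C)(C)C)ccc1OCc1ccccc1 | intermediate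
17 | 2,2,2-trichloroethyl (2R,3S,4R)-2-(4-benzyloxy-3-methoxyphenyl)-4-[(4-benzyloxy-3-methoxyphenyl)methyl]-3-[(tert-butyldiphenylsilyloxy)methyl]-4-(triethylsilyloxy)oxolane-2-carboxylate | COc1cc(C[C@]2(O[Si](CC)(CC)CC)CO[C@@](C(=O)OCC(Cl)(Cl)Cl)(c3ccc(OCc4ccccc4)c(OC)c3)[C@@H]2CO[Si](c3ccccc3)(c3ccccc3)C(C)(C)C)ccc1OCc1ccccc1 | intermediate
18 | (2R,3S,4R)-2-(4-benzyloxy-3-methoxyphenyl)-4-[(4-benzyloxy-3-methoxyphenyl)methyl]-3-[(tert-butyldiphenylsilyloxy)methyl]-4-(triethylsilyloxy)oxolane-2-carboxylic acid | COc1cc(C[C@]2(O[Si](CC)(CC)CC)CO[C@@](C(=O)O)(c3ccc(OCc4ccccc4)c(OC)c3)[C@@H]2CO[Si](c3ccccc3)(c3ccccc3)C(C)(C)C)ccc1OCc1ccccc1 | intermediate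
19 | (2S,3S,4R)-2-(4-benzyloxy-3-methoxyphenyl)-4-[(4-benzyloxy-3-methoxyphenyl)methyl]-3-[(tert-butyldiphenylsilyloxy)methyl]-4-(triethylsilyloxy)oxolane (2,3-cis) | COc1cc(C[C@]2(O[Si](CC)(CC)CC)CO[C@H](c3ccc(OCc4ccccc4)c(OC)c3)[C@@H]2CO[Si](c3ccccc3)(c3ccccc3)C(C)(C)C)ccc1OCc1ccccc1 | intermediate
20 | (2R,3S,4R)-2-(4-benzyloxy-3-methoxyphenyl)-4-[(4-benzyloxy-3-methoxyphenyl)methyl]-3-[(tert-butyldiphenylsilyloxy)methyl]-4-(triethylsilyloxy)oxolane (2,3-trans) | COc1cc(C[C@]2(O[Si](CC)(CC)CC)CO[C@@H](c3ccc(OCc4ccccc4)c(OC)c3)[C@@H]2CO[Si](c3ccccc3)(c3ccccc3)C(C)(C)C)ccc1OCc1ccccc1 | intermediate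
21 | (3R,4S,5R)-5-(4-benzyloxy-3-methoxyphenyl)-3-[(4-benzyloxy-3-methoxyphenyl)methyl]-4-(hydroxymethyl)oxolan-3-ol | COc1cc(C[C@]2(O)CO[C@@H](c3ccc(OCc4ccccc4)c(OC)c3)[C@@H]2CO)ccc1OCc1ccccc1 | intermediate
22 | (3R,4S,5R)-5-(4-hydroxy-3-methoxyphenyl)-3-[(4-hydroxy-3-methoxyphenyl)methyl]-4-(hydroxymethyl)oxolan-3-ol | COc1cc(C[C@]2(O)CO[C@@H](c3ccc(O)c(OC)c3)[C@@H]2CO)ccc1O | target

**Step count**
Total step count: 16. Longest linear sequence: 13 steps (1–6, 8, 9, 12–16).

**Steps most likely to fail**

**Step 12.**
- What may go wrong: capture of the carbene by the flanked oxetane oxygen may be too slow. The bulky donor/acceptor carbene would then be lost to azine or dimer formation or to attack on the electron-rich rings. Migration of C5 may also compete with migration of C3.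
- Fallback idea: separate the ring enlargement from the introduction of the aryl group.
- Route: it sets out from 12. The small and more electrophilic carbene from ethyl diazoacetate is the best documented partner for oxetane enlargement. Under Cu(hfacac)2 (copper bis(hexafluoroacetylacetonate)) in CH2Cl2 at reflux with slow addition, it is inserted into the same O1–C3 bond.
- This gives ethyl (2R,3S,4R)-4-(Ar-methyl)-3-[(tert-butyldiphenylsilyloxy)methyl]-4-(triethylsilyloxy)oxolane-2-carboxylate F1, whose C2 epimer is equally useful.
- LiOH in aqueous THF at rt then gives the corresponding oxolane-2-carboxylic acid F2.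
- Nickel/photoredox decarboxylative arylation of this alpha-oxy acid with bromide 9 follows (Ir[dF(CF3)ppy]2(dtbbpy)PF6, NiCl2·glyme, dtbbpy, Cs2CO3, DMF, blue LEDs). It should attach the aryl group on the face anti to the C3 side chain.
- The fallback comes back to the route at 20, so steps 13 and 14 are not needed.

**Step 14.**
- What may go wrong: the strongly stabilised C2 radical may be oxidised further to the oxocarbenium ion, or may couple with thiyl radicals, instead of accepting hydrogen. The excited acridinium may degrade the electron-rich rings. The equilibration may also stall before the trans isomer dominates.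
- Fallback idea: a Barton decarboxylation, a radical chain in which no oxidant is present.
- Route: it sets out from 18. DCC coupling with N-hydroxypyridine-2-thione in CH2Cl2 in the dark gives the O-acyl thiohydroxamate of acid 18 F3.
- Visible-light photolysis in benzene with excess PhSH releases the same C2 radical, which is reduced by the thiol.
- Continued irradiation keeps the thiyl/thiol couple running, so that the C2–H epimers equilibrate.
- The fallback comes back to the route at 20.

**Step 6.**
- What may go wrong: facial selectivity may be poor, because a single substituent on an almost flat ring may not differentiate the two faces enough for the small dioxirane.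
- Fallback idea: use a bulkier oxidant and close the epoxide in a separate operation.
- Route: it sets out from 6. Upjohn dihydroxylation (OsO4 cat., NMO, acetone/H2O) should add to the face away from the side chain. The product is (2R,3S)-2-[(tert-butyldiphenylsilyloxy)methyl]-3-(hydroxymethyl)oxetan-3-ol F4, from which a minor diastereomer is more easily separated.
- Selective sulfonylation of the primary hydroxyl (TsCl, pyridine, 0 °C) gives [(2R,3R)-2-[(tert-butyldiphenylsilyloxy)methyl]-3-hydroxyoxetan-3-yl]methyl 4-methylbenzenesulfonate F5.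
- K2CO3 in MeOH then closes the epoxide with the tertiary C–O bond intact.
- The fallback comes back to the route at 7.

**Further compounds**
F1 | step 12 | ethyl (2R,3S,4R)-4-[(4-benzyloxy-3-methoxyphenyl)methyl]-3-[(tert-butyldiphenylsilyloxy)methyl]-4-(triethylsilyloxy)oxolane-2-carboxylate | COc1cc(C[C@]2(O[Si](CC)(CC)CC)CO[C@@H](C(=O)OCC)[C@@H]2CO[Si](c3ccccc3)(c3ccccc3)C(C)(C)C)ccc1OCc1ccccc1
F2 | step 12 | (2R,3S,4R)-4-[(4-benzyloxy-3-methoxyphenyl)methyl]-3-[(tert-butyldiphenylsilyloxy)methyl]-4-(triethylsilyloxy)oxolane-2-carboxylic acid | COc1cc(C[C@]2(O[Si](CC)(CC)CC)CO[C@@H](C(=O)O)[C@@H]2CO[Si](c3ccccc3)(c3ccccc3)C(C)(C)C)ccc1OCc1ccccc1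
F3 | step 14 | 2-thioxopyridin-1(2H)-yl ester (O-acyl thiohydroxamate) of acid 18 | COc1cc(C[C@]2(O[Si](CC)(CC)CC)CO[C@@](C(=O)On3ccccc3=S)(c3ccc(OCc4ccccc4)c(OC)c3)[C@@H]2CO[Si](c3ccccc3)(c3ccccc3)C(C)(C)C)ccc1OCc1ccccc1
F4 | step 6 | (2R,3S)-2-[(tert-butyldiphenylsilyloxy)methyl]-3-(hydroxymethyl)oxetan-3-ol | OC[C@]1(O)CO[C@@H]1CO[Si](c2ccccc2)(c2ccccc2)C(C)(C)C
F5 | step 6 | [(2R,3R)-2-[(tert-butyldiphenylsilyloxy)methyl]-3-hydroxyoxetan-3-yl]methyl 4-methylbenzenesulfonate | Cc1ccc(S(=O)(=O)OC[C@]2(O)CO[C@@H]2CO[Si](c3ccccc3)(c3ccccc3)C(C)(C)C)cc1
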